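**Retrosynthetic overview**
1. Cut the hindered biaryl bond between ring B (the carbon flanked by two OMe groups) and ring C (the carbon para to the phenol OH). Both carbons are innately nucleophilic.
2. Ring C is therefore used with inverted polarity: 2-prenyl-1,4-benzoquinone acts as the 4-hydroxy-3-prenylphenyl cation, a vinylogous enolonium equivalent. Ring B is the 4-lithio derivative of 2,3,5-trimethoxybiphenyl, and Zn/AcOH re-aromatises in the same flask to give the free phenol without protecting groups.
3. 2,3,5-Trimethoxybiphenyl comes from 5-bromovanillin (Suzuki coupling, then Dakin oxidation and double O-methylation). The quinone comes from 1,4-benzoquinone by decarboxylative radical prenylation.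
4. No ring is built, since all three six-membered rings are bought. A–B is joined first and B–C last, with ring C passing through quinone, quinol and phenol.

Assumption: the target SMILES has no stereocentre and no configurationally stable biaryl axis (ring C carries only H ortho to the hindered bond). The compound is achiral, so no stereocontrol is needed.

**Step 1**
Reactants: 1 5-bromovanillin; 2 phenylboronic acid
Product: 3 5-phenylvanillin
Conditions: Pd(dppf)Cl2 (2 mol %), K2CO3, dioxane/H2O, 85 °C
Reagents that add atoms: none
Why: Suzuki–Miyaura coupling of the aryl bromide in aqueous base, which tolerates the free phenol and the aldehyde and fixes the phenyl group ortho to the future C4 methoxy group.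

**Step 2**
Reactants: 3 5-phenylvanillin
Product: 5 2,3,5-trimethoxybiphenyl, via 2-methoxy-6-phenylhydroquinone 4 (not isolated)
Conditions: 30% H2O2 (1.1 equiv), NaOH aq, THF, 0 °C to rt, N2; then Me2SO4, NaOH aq, Bu4NHSO4 (cat.), 40 °C
Reagents that add atoms: hydrogen peroxide, OO; dimethyl sulfate, COS(=O)(=O)OC
Why: Dakin oxidation of a p-hydroxybenzaldehyde (aryl migration to oxygen, with the aldehyde carbon lost as formate) gives an air-sensitive hydroquinone, which is trapped at once by double Williamson O-methylation.

**Step 3**
Reactants: 6 1,4-benzoquinone (2 equiv); 7 4-methylpent-3-enoic acid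
Product: 8 2-prenyl-1,4-benzoquinone
Conditions: AgNO3 (20 mol %), (NH4)2S2O8, MeCN/H2O, 65 °C
Reagents that add atoms: none
Why: Jacobsen–Torssell (Minisci-type) decarboxylative radical alkylation, in which Ag(II)/persulfate turns the acid into the nucleophilic prenyl radical, this adds through its unhindered primary terminus to the electron-poor quinone, and the adduct is re-oxidised to the quinone.

**Step 4 (key step)**
Reactants: 5 2,3,5-trimethoxybiphenyl; 8 2-prenyl-1,4-benzoquinone
Product: 11 sanshamycin B, via aryllithium 9 (not isolated), via p-quinol 10 (not isolated)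
Conditions: n-BuLi, THF, 0 °C to rt; cannulate into 8 (1.3 equiv), THF, −78 °C; then AcOH, Zn dust, −78 °C to rt
Reagents that add atoms: none
Why: Directed ortho-metalation removes the only C–H flanked by two OMe groups, the di-ortho-substituted aryllithium adds 1,2 to the quinone carbonyl flanked by two hydrogens (the other is shielded by the prenyl group) so that two innately nucleophilic aryl carbons are joined, and Zn/AcOH reductive aromatisation of the p-quinol (vinylogous α-ketol reduction with loss of water) gives the free phenol and erases the racemic quinol stereocentre.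

**Compound list**
1 | 5-bromovanillin (3-bromo-4-hydroxy-5-methoxybenzaldehyde) | COc1cc(C=O)cc(Br)c1O | starting material
2 | phenylboronic acid | OB(O)c1ccccc1 | starting material
3 | 5-phenylvanillin (6-hydroxy-5-methoxybiphenyl-3-carbaldehyde) | COc1cc(C=O)cc(-c2ccccc2)c1O | intermediate
4 | 2-methoxy-6-phenylhydroquinone (3-methoxybiphenyl-2,5-diol) | COc1cc(O)cc(-c2ccccc2)c1O | intermediate
5 | 2,3,5-trimethoxybiphenyl | COc1cc(OC)c(OC)c(-c2ccccc2)c1 | intermediate
6 | 1,4-benzoquinone | O=C1C=CC(=O)C=C1 | starting material
7 | 4-methylpent-3-enoic acid | CC(C)=CCC(=O)O | starting material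
8 | 2-prenyl-1,4-benzoquinone (2-(3-methylbut-2-enyl)cyclohexa-2,5-diene-1,4-dione) | CC(C)=CCC1=CC(=O)C=CC1=O | intermediate
9 | 4-lithio-2,3,5-trimethoxybiphenyl | COc1cc(-c2ccccc2)c(OC)c(OC)c1[Li] | intermediate
10 | 4-hydroxy-2-prenyl-4-(2,3,5-trimethoxybiphenyl-4-yl)cyclohexa-2,5-dien-1-one (racemic; formed as its lithium alkoxide and protonated by AcOH) | O=C1C=CC(O)(c2c(OC)cc(-c3ccccc3)c(OC)c2OC)C=C1CC=C(C)C | intermediate
11 | sanshamycin B | COc1cc(-c2ccccc2)c(OC)c(OC)c1-c1ccc(O)c(CC=C(C)C)c1 | target

**Step count**
- Total steps: 4.
- Longest linear sequence: 3 (steps 1, 2 and 4).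

**Steps most likely to fail**

**Step 4 (highest risk).**
- The hindered, basic aryllithium may transfer an electron to the quinone.
- It may deprotonate the doubly activated CH2 of 8, or partly attack the carbonyl next to the prenyl group.
- The electron-rich aryl group of 10 could also migrate (dienone–phenol shift) before reduction.

The fallback sets out from 5 and comes back at 11, and it moves the prenylation to after the coupling.
- Compound 5 is lithiated to 9 as before and added to commercial 4,4-dimethoxycyclohexa-2,5-dien-1-one. This electrophile is symmetrical, non-enolisable and a much poorer electron acceptor. The product is 4,4-dimethoxy-1-(2,3,5-trimethoxybiphenyl-4-yl)cyclohexa-2,5-dien-1-ol F1.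
- Aqueous acetic acid hydrolyses the ketal to 4-hydroxy-4-(2,3,5-trimethoxybiphenyl-4-yl)cyclohexa-2,5-dien-1-one F2.
- Zinc in the same medium reduces this to 4-(2,3,5-trimethoxybiphenyl-4-yl)phenol F3.
- The sodium phenoxide of F3 (NaH, toluene) is C-alkylated with prenyl bromide at one of its two equivalent ortho positions (the para position is blocked) to give 11.

**Step 3.**
- Polyalkylation is possible.
- Some attack through the tertiary radical terminus may occur.
- Ag(II)/persulfate may oxidise the trisubstituted alkene, which would lower the yield.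

The fallback sets out from 6 and comes back at 8, and it replaces the radical by a polar addition and rearrangement.
- Prenylindium sesquibromide (prenyl bromide, In, DMF) adds 1,2 to 6 through its γ-carbon to give 4-hydroxy-4-(2-methylbut-3-en-2-yl)cyclohexa-2,5-dien-1-one F4.
- Gentle warming triggers an aromatisation-driven [3,3] Cope shift to 2-prenylhydroquinone F5.
- Ag2O in ether oxidises F5 to 8.

**Step 2.**
- Residual peroxide or air in base can oxidise hydroquinone 4 to the quinone.
- The OH flanked by OMe and Ph may methylate sluggishly in water.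

The fallback sets out from 3 and comes back at 5, and it never generates a hydroquinone.
- Compound 3 is first O-methylated (MeI, K2CO3, acetone) to 5,6-dimethoxybiphenyl-3-carbaldehyde F6.
- Baeyer–Villiger oxidation with mCPBA in CH2Cl2 gives 5,6-dimethoxybiphenyl-3-yl formate F7.
- K2CO3 in MeOH cleaves the formate to 5,6-dimethoxybiphenyl-3-ol F8.
- MeI/K2CO3 methylates F8 to 5.

**Further compounds**
F1 | step 4 | 4,4-dimethoxy-1-(2,3,5-trimethoxybiphenyl-4-yl)cyclohexa-2,5-dien-1-ol | COc1cc(-c2ccccc2)c(OC)c(OC)c1C1(O)C=CC(OC)(OC)C=C1
F2 | step 4 | 4-hydroxy-4-(2,3,5-trimethoxybiphenyl-4-yl)cyclohexa-2,5-dien-1-one | COc1cc(-c2ccccc2)c(OC)c(OC)c1C1(O)C=CC(=O)C=C1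
F3 | step 4 | 4-(2,3,5-trimethoxybiphenyl-4-yl)phenol | COc1cc(-c2ccccc2)c(OC)c(OC)c1-c1ccc(O)cc1
F4 | step 3 | 4-hydroxy-4-(2-methylbut-3-en-2-yl)cyclohexa-2,5-dien-1-one | C=CC(C)(C)C1(O)C=CC(=O)C=C1
F5 | step 3 | 2-prenylhydroquinone | CC(C)=CCc1cc(O)ccc1O
F6 | step 2 | 5,6-dimethoxybiphenyl-3-carbaldehyde | COc1cc(C=O)cc(-c2ccccc2)c1OC
F7 | step 2 | 5,6-dimethoxybiphenyl-3-yl formate | COc1cc(OC=O)cc(-c2ccccc2)c1OC
F8 | step 2 | 5,6-dimethoxybiphenyl-3-ol | COc1cc(O)cc(-c2ccccc2)c1OC
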